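The quinone ring (C1–C4, C4a, C8a) is cut into three parts: the arene edge C4a–C8a, the C2=C3 unit as a terminal alkyne that already carries the (R)-acyloxy side chain, and C1 and C4 as carbonyl ligands of Cr(CO)6. A Dötz benzannulation of an aryl(methoxy)carbene complex with this propargylic ester forms C3–C4, C1–C2 and C1–C8a and closes the last ring in one operation. Oxidation in the same flask gives the quinone. The step exploits the symmetry of the 5,8-dioxygenated benzenoid ring: both alkyne orientations give the same quinone. C1′ is set beforehand by reduction of an acyclic ynone.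

Key step: step 7

Assumption: positions are numbered as in 1,4-naphthoquinone (C1 and C4 carbonyl carbons, C2 bearing the side chain, C1′ the stereocentre), and the acids 6 and 13 are taken as catalogue compounds.

Step 1
Reactants: 1 hydroquinone
Product: 2 1,4-bis(methoxymethoxy)benzene
Conditions: NaH, MOMCl, DMF, 0 °C → rt
Reagents that add atoms: chloromethyl methyl ether (MOMCl), COCCl
Why: Williamson-type O-alkylation of the bis-phenoxide gives the bis-acetal, whose oxygen atoms later direct the lithiation and come off under mild acid.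

Step 2
Reactants: 2 1,4-bis(methoxymethoxy)benzene
Product: 5 pentacarbonyl{[2,5-bis(methoxymethoxy)phenyl](methoxy)carbene}chromium, via aryllithium 3 (not isolated), via lithium acylchromate 4 (not isolated)
Conditions: n-BuLi, TMEDA, Et2O, 0 °C → rt; Cr(CO)6, Et2O, rt; then MeOTf, CH2Cl2, 0 °C → rt
Reagents that add atoms: chromium hexacarbonyl, O=C=[Cr](=C=O)(=C=O)(=C=O)(=C=O)=C=O; methyl trifluoromethanesulfonate (MeOTf), COS(=O)(=O)C(F)(F)F
Why: Directed ortho-metalation (all four ring C–H positions of 2 are equivalent, so only one aryllithium can form) followed by the Fischer carbene synthesis, that is addition of the aryllithium to a CO ligand and O-methylation of the acylate, is the standard entry to aryl(methoxy)carbene complexes of zerovalent chromium.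

Step 3
Reactants: 6 4-methylpent-3-enoic acid
Product: 8 N-methoxy-N,4-dimethylpent-3-enamide, via acyl imidazole 7 (not isolated)
Conditions: 1,1′-carbonyldiimidazole, CH2Cl2, rt; then MeNH(OMe)·HCl, rt
Reagents that add atoms: N,O-dimethylhydroxylamine hydrochloride, CNOC.Cl
Why: Amide coupling through the acyl imidazole runs under nearly neutral conditions and should give the Weinreb amide without moving the β,γ-double bond into conjugation.

Step 4
Reactants: 8 N-methoxy-N,4-dimethylpent-3-enamide
Product: 10 6-methylhept-5-en-1-yn-3-one, via magnesium hemiaminal 9 (not isolated)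
Conditions: HC≡CMgBr, THF, 0 °C; inverse quench into cold 1 M aq HCl
Reagents that add atoms: ethynylmagnesium bromide, C#C[Mg]Br
Why: Weinreb ketone synthesis, in which the chelated tetrahedral adduct 9 stops the addition at the ketone stage and the inverse acidic quench protonates the released amine before it can add to the ynone.

Step 5
Reactants: 10 6-methylhept-5-en-1-yn-3-one
Product: 12 (R)-6-methylhept-5-en-1-yn-3-ol, via borinate 11 (not isolated)
Conditions: (R)-Alpine-Borane, concentrated THF solution, 0 °C → rt; then HOCH2CH2NH2, Et2O, 0 °C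
Reagents that add atoms: none
Why: Midland reduction, in which hydride passes from the pinanyl C–H to the ketone through a boat-like six-membered transition state with the slim ethynyl group, not the CH2 of the prenyl arm, next to the pinane methyl group, so that the reagent derived from (+)-α-pinene should give the (R)-carbinol (C1′ of the target) under neutral conditions that leave the β,γ-alkene in place.

Step 6
Reactants: 12 (R)-6-methylhept-5-en-1-yn-3-ol; 13 3,4-dimethylpent-3-enoic acid
Product: 14 (R)-6-methylhept-5-en-1-yn-3-yl 3,4-dimethylpent-3-enoate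
Conditions: N,N′-dicyclohexylcarbodiimide, DMAP (cat.), CH2Cl2, 0 °C → rt
Reagents that add atoms: none
Why: Steglich esterification acylates the oxygen only, so the C–O bond at the stereocentre is untouched and the (R) configuration is retained.

Step 7
Reactants: 5 pentacarbonyl{[2,5-bis(methoxymethoxy)phenyl](methoxy)carbene}chromium; 14 (R)-6-methylhept-5-en-1-yn-3-yl 3,4-dimethylpent-3-enoate
Product: 16 (R)-1-[5,8-bis(methoxymethoxy)-1,4-dioxo-1,4-dihydronaphthalen-2-yl]-4-methylpent-3-enyl 3,4-dimethylpent-3-enoate, via naphthol tricarbonylchromium complex 15 (not isolated)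
Conditions: degassed THF, 50 °C, Ar; then (NH4)2Ce(NO3)6, MeCN/H2O, 0 °C
Reagents that add atoms: water, O
Why: Dötz benzannulation, a formal [3+2+1] cycloaddition: loss of one CO from 5 (helped by the ortho OMOM oxygen) opens a site for the terminal alkyne of 14, which inserts into the Cr=C bond (C3–C4), and a CO ligand then inserts (C1–C2) to give an η4-arylvinylketene complex. The ring closes by 6π-electrocyclisation of this ketene onto the free ortho carbon of the arene (C1–C8a), and tautomerisation gives the 4-methoxy-1-naphthol complex 15. (NH4)2Ce(NO3)6 then strips the metal and oxidises the p-methoxynaphthol ring, the most electron-rich ring, to the quinone with loss of methanol, water delivering the C4 oxygen. No new stereocentre remains, since the planar chirality of 15 vanishes on decomplexation and C1′ takes part in no bond change and keeps its (R) configuration. Regioselectivity is not needed, because the 5,8-bis(OMOM) ring is symmetric and both alkyne orientations end in the same quinone (the terminal alkyne should in any case place the side chain next to C1–OH). Chemoselectivity for the alkyne over the tri- and tetrasubstituted alkenes rests on the much faster insertion of an unhindered alkyne, and the low temperature and neutral medium are chosen to keep the benzylic acyloxy group of 15 from ionising before the oxidation.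

Step 8
Reactants: 16 (R)-1-[5,8-bis(methoxymethoxy)-1,4-dioxo-1,4-dihydronaphthalen-2-yl]-4-methylpent-3-enyl 3,4-dimethylpent-3-enoate
Product: 17 (R)-1-(5,8-dihydroxy-1,4-dioxo-1,4-dihydronaphthalen-2-yl)-4-methylpent-3-enyl 3,4-dimethylpent-3-enoate (target)
Conditions: 3 M aq HCl, THF, rt
Reagents that add atoms: none
Why: Acid-catalysed acetal hydrolysis, made easy because the peri carbonyl groups turn both aryloxy groups into good leaving groups that end as chelated phenols, while dilute acid without an alcohol cosolvent should leave the ester, both alkenes and C1′ untouched.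

Compound list
1 | hydroquinone | Oc1ccc(O)cc1 | starting material
2 | 1,4-bis(methoxymethoxy)benzene | COCOc1ccc(OCOC)cc1 | intermediate
3 | 2,5-bis(methoxymethoxy)phenyllithium | [Li]c1cc(OCOC)ccc1OCOC | intermediate
4 | lithium pentacarbonyl[2,5-bis(methoxymethoxy)benzoyl]chromate | [Li+].[O-]C(c1cc(OCOC)ccc1OCOC)=[Cr](=C=O)(=C=O)(=C=O)(=C=O)=C=O | intermediate
5 | pentacarbonyl{[2,5-bis(methoxymethoxy)phenyl](methoxy)carbene}chromium | COC(c1cc(OCOC)ccc1OCOC)=[Cr](=C=O)(=C=O)(=C=O)(=C=O)=C=O | intermediate
6 | 4-methylpent-3-enoic acid | CC(C)=CCC(=O)O | starting material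
7 | 1-(4-methylpent-3-enoyl)imidazole | CC(C)=CCC(=O)n1ccnc1 | intermediate
8 | N-methoxy-N,4-dimethylpent-3-enamide | CON(C)C(=O)CC=C(C)C | intermediate
9 | bromomagnesium 3-[methoxy(methyl)amino]-6-methylhept-5-en-1-yn-3-olate | C#CC(CC=C(C)C)(O[Mg]Br)N(C)OC | intermediate
10 | 6-methylhept-5-en-1-yn-3-one | C#CC(=O)CC=C(C)C | intermediate
11 | 9-[(R)-6-methylhept-5-en-1-yn-3-yloxy]-9-borabicyclo[3.3.1]nonane | CC(C)=CC[C@@H](OB1C2CCCC1CCC2)C#C | intermediate
12 | (R)-6-methylhept-5-en-1-yn-3-ol | CC(C)=CC[C@@H](O)C#C | intermediate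
13 | 3,4-dimethylpent-3-enoic acid | CC(C)=C(C)CC(=O)O | starting material
14 | (R)-6-methylhept-5-en-1-yn-3-yl 3,4-dimethylpent-3-enoate | CC(C)=CC[C@@H](OC(=O)CC(C)=C(C)C)C#C | intermediate
15 | tricarbonylchromium complex (η6, written as two parts) of (R)-1-[1-hydroxy-4-methoxy-5,8-bis(methoxymethoxy)naphthalen-2-yl]-4-methylpent-3-enyl 3,4-dimethylpent-3-enoate | CC(C)=CC[C@@H](OC(=O)CC(C)=C(C)C)c1cc(OC)c2c(OCOC)ccc(OCOC)c2c1O.O=C=[Cr](=C=O)=C=O | intermediate
16 | (R)-1-[5,8-bis(methoxymethoxy)-1,4-dioxo-1,4-dihydronaphthalen-2-yl]-4-methylpent-3-enyl 3,4-dimethylpent-3-enoate | CC(C)=CC[C@@H](OC(=O)CC(C)=C(C)C)C1=CC(=O)c2c(OCOC)ccc(OCOC)c2C1=O | intermediate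
17 | (R)-1-(5,8-dihydroxy-1,4-dioxo-1,4-dihydronaphthalen-2-yl)-4-methylpent-3-enyl 3,4-dimethylpent-3-enoate | CC(C)=CC[C@@H](OC(=O)CC(C)=C(C)C)C1=CC(=O)c2c(O)ccc(O)c2C1=O | target

Total step count: 8. Longest linear sequence: 6 steps (6 → 8 → 10 → 12 → 14 → 16 → 17).

Steps most likely to fail

**Step 7.**
- What may go wrong: the benzylic acyloxy group may ionise while the material sits at the electron-rich naphthol stage, costing the ester or eroding the configuration. The neighbouring ester carbonyl may also divert the vinylcarbene away from CO insertion.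
- The fallback sets out from 12 (with 5) and comes back at 17. The ester is brought in last.
- Alcohol 12 is silylated (TBSCl, imidazole, DMF) to (R)-tert-butyldimethyl[(6-methylhept-5-en-1-yn-3-yl)oxy]silane F1.
- Benzannulation of F1 with 5 as in step 7 gives the silyloxy naphthol tricarbonylchromium complex F2, which (NH4)2Ce(NO3)6 oxidises in the same flask to the silyloxy bis(methoxymethoxy) quinone F3.
- Aqueous HCl in THF removes the silyl group and both acetals to give F4.
- Steglich acylation of F4 with 13 (N,N′-dicyclohexylcarbodiimide, DMAP, CH2Cl2) should occur only at the side-chain hydroxyl, because both peri hydroxyls are held in hydrogen bonds to the quinone carbonyls. This gives 17.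

**Step 8.**
- What may go wrong: once the free naphthazarin has formed, acid may promote ionisation at C1′, with loss of the ester or of configuration. The alkenes may be protonated, or cleavage of the second acetal may stay incomplete.
- The fallback sets out from 14 and comes back at 17. It replaces acetal hydrolysis by oxidative unmasking.
- Purchased 1,4-dimethoxybenzene is lithiated (n-BuLi, TMEDA) to 2,5-dimethoxyphenyllithium F5.
- F5 adds to Cr(CO)6 to give lithium pentacarbonyl(2,5-dimethoxybenzoyl)chromate F6, and MeOTf converts this into pentacarbonyl[(2,5-dimethoxyphenyl)(methoxy)carbene]chromium F7.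
- Benzannulation of F7 with 14 as in step 7 leads, by way of the trimethoxynaphthol tricarbonylchromium complex F8, to the 5,8-dimethoxy-1,4-naphthoquinone ester F9.
- Oxidative demethylation (AgO, aq HNO3, acetone, short contact) takes the dimethoxy ring to a second quinone, the naphthalene-1,4,5,8-tetraone ester F10.
- Reductive work-up with Na2S2O4 should then give 17.

**Step 5.**
- What may go wrong: poor discrimination of the ketone faces if the reduction is slow and dehydroboration of the reagent competes. The terminal ynone may also decompose or isomerise during the long reaction.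
- The fallback sets out from 8 and comes back at 12. It replaces the stoichiometric borane by catalytic transfer hydrogenation of a sturdier silyl ynone.
- Lithium trimethylsilylacetylide adds to 8 (THF, −78 °C, acidic quench) to give 6-methyl-1-(trimethylsilyl)hept-5-en-1-yn-3-one F11.
- Noyori transfer hydrogenation with RuCl[(R,R)-TsDPEN](p-cymene) in i-PrOH should give (R)-6-methyl-1-(trimethylsilyl)hept-5-en-1-yn-3-ol F12, the alkynyl group taking the place of the aryl group in the usual model.
- K2CO3 in MeOH removes the silyl group to give 12.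

Further compounds
F1 | step 7 | (R)-tert-butyldimethyl[(6-methylhept-5-en-1-yn-3-yl)oxy]silane | CC(C)=CC[C@@H](O[Si](C)(C)C(C)(C)C)C#C
F2 | step 7 | tricarbonylchromium complex of 2-[(R)-1-(tert-butyldimethylsilyloxy)-4-methylpent-3-enyl]-4-methoxy-5,8-bis(methoxymethoxy)naphthalen-1-ol | CC(C)=CC[C@@H](O[Si](C)(C)C(C)(C)C)c1cc(OC)c2c(OCOC)ccc(OCOC)c2c1O.O=C=[Cr](=C=O)=C=O
F3 | step 7 | 2-[(R)-1-(tert-butyldimethylsilyloxy)-4-methylpent-3-enyl]-5,8-bis(methoxymethoxy)naphthalene-1,4-dione | CC(C)=CC[C@@H](O[Si](C)(C)C(C)(C)C)C1=CC(=O)c2c(OCOC)ccc(OCOC)c2C1=O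
F4 | step 7 | 5,8-dihydroxy-2-[(R)-1-hydroxy-4-methylpent-3-enyl]naphthalene-1,4-dione | CC(C)=CC[C@@H](O)C1=CC(=O)c2c(O)ccc(O)c2C1=O
F5 | step 8 | 2,5-dimethoxyphenyllithium | [Li]c1cc(OC)ccc1OC
F6 | step 8 | lithium pentacarbonyl(2,5-dimethoxybenzoyl)chromate | [Li+].[O-]C(c1cc(OC)ccc1OC)=[Cr](=C=O)(=C=O)(=C=O)(=C=O)=C=O
F7 | step 8 | pentacarbonyl[(2,5-dimethoxyphenyl)(methoxy)carbene]chromium | COC(c1cc(OC)ccc1OC)=[Cr](=C=O)(=C=O)(=C=O)(=C=O)=C=O
F8 | step 8 | tricarbonylchromium complex of (R)-1-(1-hydroxy-4,5,8-trimethoxynaphthalen-2-yl)-4-methylpent-3-enyl 3,4-dimethylpent-3-enoate | CC(C)=CC[C@@H](OC(=O)CC(C)=C(C)C)c1cc(OC)c2c(OC)ccc(OC)c2c1O.O=C=[Cr](=C=O)=C=O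
F9 | step 8 | (R)-1-(5,8-dimethoxy-1,4-dioxo-1,4-dihydronaphthalen-2-yl)-4-methylpent-3-enyl 3,4-dimethylpent-3-enoate | CC(C)=CC[C@@H](OC(=O)CC(C)=C(C)C)C1=CC(=O)c2c(OC)ccc(OC)c2C1=O
F10 | step 8 | (R)-4-methyl-1-(1,4,5,8-tetraoxo-1,4,5,8-tetrahydronaphthalen-2-yl)pent-3-enyl 3,4-dimethylpent-3-enoate | CC(C)=CC[C@@H](OC(=O)CC(C)=C(C)C)C1=CC(=O)C2=C(C1=O)C(=O)C=CC2=O
F11 | step 5 | 6-methyl-1-(trimethylsilyl)hept-5-en-1-yn-3-one | CC(C)=CCC(=O)C#C[Si](C)(C)C
F12 | step 5 | (R)-6-methyl-1-(trimethylsilyl)hept-5-en-1-yn-3-ol | CC(C)=CC[C@@H](O)C#C[Si](C)(C)C
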